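C3–C4 of ring C is cut first (after the two O-benzyl groups, the 3-O-methyl group and the C2=C3 unsaturation are taken back), then the O1–C2 ether. Ring A goes back to syringol by cutting its C–CHO bond and the C–O bonds of the future O1 and O5.
In the 4-pyranone ring C, the neighbouring carbons C3 (C–OMe) and C4 (C=O) both carry oxygen. Together they are an oxidised, enolised α-hydroxy ketone, so each can start as a formyl carbon: C4 on ring A, C3 on the carbon bearing O1 and ring B.
Forward, ring A is fully oxygenated and formylated first. Ring B with its two-carbon unit is then attached through the O1–C2 ether, ring C closes last through C3–C4, and oxidation, methylation and debenzylation follow.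
The target has no stereocentre. C2 and C3 are stereogenic only in racemic intermediates, and both become sp2 in step 11.

Key step: step 10

Remark: the target SMILES contains no stereocentre and no stereogenic double bond, so the compound is achiral and no absolute control is needed. Chiral intermediates 9–14 are racemic and one enantiomer is drawn.

Step 1
Reactants: 1 2,6-dimethoxyphenol (syringol)
Product: 2 2-(benzyloxy)-1,3-dimethoxybenzene
Conditions: BnBr, K2CO3, DMF, 50 °C
Reagents that add atoms: benzyl bromide, BrCc1ccccc1
Why: Williamson ether synthesis; the phenoxide is alkylated by the reactive benzylic bromide, which masks the future 7-OH and removes the para-directing free phenol before bromination.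

Step 2
Reactants: 2 2-(benzyloxy)-1,3-dimethoxybenzene
Product: 3 3-(benzyloxy)-1,5-dibromo-2,4-dimethoxybenzene
Conditions: NBS (2.1 equiv), MeCN, 0 °C to rt, dark
Reagents that add atoms: N-bromosuccinimide, O=C1CCC(=O)N1Br
Why: Electrophilic aromatic bromination; each attacked position is ortho to one methoxy group and para to the other, whereas the central benzyloxy group is twisted out of conjugation and activates its para position only weakly, the pattern known for 1,2,3-trialkoxybenzenes.

Step 3
Reactants: 3 3-(benzyloxy)-1,5-dibromo-2,4-dimethoxybenzene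
Product: 4 5-(benzyloxy)-4,6-dimethoxybenzene-1,3-diol
Conditions: Cu(acac)2 (10 mol %), N,N'-bis(4-hydroxy-2,6-dimethylphenyl)oxalamide (10 mol %), LiOH·H2O, DMSO–H2O 4:1, 90 °C, Ar; then 1 M HCl
Reagents that add atoms: lithium hydroxide, [Li+].[OH-]
Why: Ullmann-type copper-catalysed hydroxylation of aryl bromides; each C–Br has only one ortho substituent, and the phenoxide formed first sits meta to the second bromide and so does not deactivate it by resonance.

Step 4
Reactants: 4 5-(benzyloxy)-4,6-dimethoxybenzene-1,3-diol
Product: 6 4-(benzyloxy)-2,6-dihydroxy-3,5-dimethoxybenzaldehyde, via aryl iminium chloride 5 (not isolated)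
Conditions: POCl3, DMF, EtOAc, 0 °C to rt; then H2O, 60 °C
Reagents that add atoms: N,N-dimethylformamide, CN(C)C=O; water, O
Why: Vilsmeier–Haack formylation; the only free ring position is ortho to both hydroxyl groups and strongly activated, as in the formylation of phloroglucinols, and iminium salt 5 is hydrolysed by the added water.

Step 5
Reactants: 6 4-(benzyloxy)-2,6-dihydroxy-3,5-dimethoxybenzaldehyde
Product: 7 2,4-bis(benzyloxy)-6-hydroxy-3,5-dimethoxybenzaldehyde
Conditions: BnBr (1.0 equiv), K2CO3 (1.1 equiv), acetone, rt to 40 °C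
Reagents that add atoms: benzyl bromide, BrCc1ccccc1
Why: Williamson mono-alkylation of a 2,6-dihydroxybenzaldehyde; the two hydroxyl groups are equivalent, and after the first benzylation the remaining one is hydrogen-bonded to the formyl oxygen and reacts much more slowly.

Step 6
Reactants: 8 methyl 4-methoxyphenylacetate
Product: 9 methyl 2-bromo-2-(4-methoxyphenyl)acetate (racemic)
Conditions: NBS, AIBN (cat.), PhCF3, reflux
Reagents that add atoms: N-bromosuccinimide, O=C1CCC(=O)N1Br
Why: Wohl–Ziegler bromination; the radical is stabilised by both the anisyl ring and the ester, so substitution occurs only at the benzylic α-carbon, and the new stereocentre forms racemic.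

Step 7
Reactants: 7 2,4-bis(benzyloxy)-6-hydroxy-3,5-dimethoxybenzaldehyde; 9 methyl 2-bromo-2-(4-methoxyphenyl)acetate
Product: 10 methyl 2-[3,5-bis(benzyloxy)-2-formyl-4,6-dimethoxyphenoxy]-2-(4-methoxyphenyl)acetate (racemic)
Conditions: K2CO3, DMF, rt to 40 °C
Reagents that add atoms: none
Why: Williamson ether synthesis at an activated α-bromo ester, the usual O-alkylation of salicylaldehydes with α-bromoarylacetates, forms O1–C2, and the low temperature keeps the ester enolate from adding to the hindered, electron-rich formyl group.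

Step 8
Reactants: 10 methyl 2-[3,5-bis(benzyloxy)-2-formyl-4,6-dimethoxyphenoxy]-2-(4-methoxyphenyl)acetate
Product: 11 2-[3,5-bis(benzyloxy)-2-(hydroxymethyl)-4,6-dimethoxyphenoxy]-2-(4-methoxyphenyl)ethan-1-ol (racemic)
Conditions: LiAlH4, THF, 0 °C; then H2O
Reagents that add atoms: none
Why: Hydride reduction with LiAlH4 takes ester and aldehyde to primary alcohols in one operation, so the two carbonyl groups need not be differentiated, and aryl, benzyl and methyl ethers are inert.

Step 9
Reactants: 11 2-[3,5-bis(benzyloxy)-2-(hydroxymethyl)-4,6-dimethoxyphenoxy]-2-(4-methoxyphenyl)ethan-1-ol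
Product: 12 2,4-bis(benzyloxy)-3,5-dimethoxy-6-[1-(4-methoxyphenyl)-2-oxoethoxy]benzaldehyde (racemic)
Conditions: Dess–Martin periodinane (2.4 equiv), NaHCO3, CH2Cl2, 0 °C to rt; used promptly
Reagents that add atoms: none
Why: Dess–Martin oxidation of both primary alcohols stops at the aldehyde level without amine base, which spares the enolisable α-aryl-α-aryloxy aldehyde, while bicarbonate keeps the electron-rich benzylic alcohol from ionising.

Step 10
Reactants: 12 2,4-bis(benzyloxy)-3,5-dimethoxy-6-[1-(4-methoxyphenyl)-2-oxoethoxy]benzaldehyde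
Product: 13 rac-(2R*,3R*)-5,7-bis(benzyloxy)-3-hydroxy-6,8-dimethoxy-2-(4-methoxyphenyl)chroman-4-one (trans-dihydroflavonol)
Conditions: 2-(pentafluorophenyl)-6,7-dihydro-5H-pyrrolo[2,1-c][1,2,4]triazol-2-ium tetrafluoroborate (20 mol %), i-Pr2NEt (20 mol %), toluene, 0.01 M (12 added by syringe pump), 30 °C, Ar
Reagents that add atoms: none
Why: Proposed new method: the triazolylidene adds reversibly to both formyl groups, proton transfer in the adduct of the aromatic aldehyde gives the aryl-conjugated hydroxy-enamine (Breslow intermediate) at C4, this acyl-anion equivalent attacks the more electrophilic, α-oxygenated aliphatic formyl carbon C3, and collapse of the alkoxide releases the carbene and leaves the C4 ketone. The closest known reaction types are the carbene-catalysed intramolecular crossed aldehyde–ketone benzoin of 2-(2-oxoalkoxy)benzaldehydes to 3-hydroxychroman-4-ones and the carbene-catalysed cyclisation of α-alkoxy dialdehydes to cyclic acyloins, whereas an aryl aldehyde tethered to an α-aryloxy aldehyde has not been shown. Ring C closes in a 6-exo-trig mode through the O1 tether. The one new stereocentre, C3, is set relative to C2 by a half-chair transition state with the 4-methoxyphenyl group pseudo-equatorial and can relax by enolisation to the diequatorial trans isomer, but both centres vanish in step 11. The step needs umpolung at C4 and not at C3 (a hydroxy-enamine at C3 could expel the aryloxide and end as an aryl ester), and ring closure ahead of dimerisation and of the 5-exo aldol of the C2 enolate; α-branching retards umpolung of the aliphatic aldehyde, the two ortho-alkoxy groups favour the carbene adduct of the aromatic one, the acidic N-C6F5 azolium needs only a weak amine base, toluene disfavours the charge-separating aryloxide loss, and high dilution with the short tether favours cyclisation. Any 4-hydroxy-3-ketone regioisomer shares the enediol with 13 and is carried to the same flavonol in step 11.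

Step 11
Reactants: 13 rac-(2R*,3R*)-5,7-bis(benzyloxy)-3-hydroxy-6,8-dimethoxy-2-(4-methoxyphenyl)chroman-4-one
Product: 15 5,7-bis(benzyloxy)-3-hydroxy-6,8-dimethoxy-2-(4-methoxyphenyl)-4H-chromen-4-one (flavonol), via chromane-3,4-dione 14 (not isolated)
Conditions: I2 (1.1 equiv), KOAc, AcOH, 100 °C
Reagents that add atoms: none
Why: Iodine-mediated dehydrogenation of a dihydroflavonol (α-hydroxy ketone to 1,2-dione through the enediol) gives dione 14, whose doubly activated C2–H tautomerises at once to the aromatic 4-pyranone, which erases both stereocentres, while acetate buffers the HI and protects the benzyl ethers.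

Step 12
Reactants: 15 5,7-bis(benzyloxy)-3-hydroxy-6,8-dimethoxy-2-(4-methoxyphenyl)-4H-chromen-4-one
Product: 16 5,7-bis(benzyloxy)-3,6,8-trimethoxy-2-(4-methoxyphenyl)-4H-chromen-4-one
Conditions: MeI, K2CO3, acetone, reflux
Reagents that add atoms: iodomethane, CI
Why: Williamson O-methylation; the enolic 3-OH is the only acidic group left, so methylation is unambiguous.

Step 13
Reactants: 16 5,7-bis(benzyloxy)-3,6,8-trimethoxy-2-(4-methoxyphenyl)-4H-chromen-4-one
Product: 17 5,7-dihydroxy-3,6,8-trimethoxy-2-(4-methoxyphenyl)-4H-chromen-4-one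
Conditions: H2 (1 atm), 10 % Pd/C, EtOAc–MeOH, rt
Reagents that add atoms: none
Why: Catalytic hydrogenolysis of aryl benzyl ethers; at 1 atm and room temperature the tetrasubstituted C2=C3 bond of the flavone and the methyl ethers should remain untouched, as is usual in flavone synthesis.

Compound list
1 | 2,6-dimethoxyphenol (syringol) | COc1cccc(OC)c1O | starting material
2 | 2-(benzyloxy)-1,3-dimethoxybenzene | COc1cccc(OC)c1OCc1ccccc1 | intermediate
3 | 3-(benzyloxy)-1,5-dibromo-2,4-dimethoxybenzene | COc1c(Br)cc(Br)c(OC)c1OCc1ccccc1 | intermediate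
4 | 5-(benzyloxy)-4,6-dimethoxybenzene-1,3-diol | COc1c(O)cc(O)c(OC)c1OCc1ccccc1 | intermediate
5 | [4-(benzyloxy)-2,6-dihydroxy-3,5-dimethoxybenzylidene]dimethyliminium chloride (not isolated) | C[N+](C)=Cc1c(O)c(OC)c(OCc2ccccc2)c(OC)c1O.[Cl-] | intermediate
6 | 4-(benzyloxy)-2,6-dihydroxy-3,5-dimethoxybenzaldehyde | COc1c(O)c(C=O)c(O)c(OC)c1OCc1ccccc1 | intermediate
7 | 2,4-bis(benzyloxy)-6-hydroxy-3,5-dimethoxybenzaldehyde | COc1c(O)c(C=O)c(OCc2ccccc2)c(OC)c1OCc1ccccc1 | intermediate
8 | methyl 4-methoxyphenylacetate | COC(=O)Cc1ccc(OC)cc1 | starting material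
9 | methyl 2-bromo-2-(4-methoxyphenyl)acetate (racemic, one enantiomer drawn) | COc1ccc([C@H](Br)C(=O)OC)cc1 | intermediate
10 | methyl 2-[3,5-bis(benzyloxy)-2-formyl-4,6-dimethoxyphenoxy]-2-(4-methoxyphenyl)acetate (racemic, one enantiomer drawn) | COc1ccc([C@@H](Oc2c(OC)c(OCc3ccccc3)c(OC)c(OCc3ccccc3)c2C=O)C(=O)OC)cc1 | intermediate
11 | 2-[3,5-bis(benzyloxy)-2-(hydroxymethyl)-4,6-dimethoxyphenoxy]-2-(4-methoxyphenyl)ethan-1-ol (racemic, one enantiomer drawn) | COc1ccc([C@@H](Oc2c(OC)c(OCc3ccccc3)c(OC)c(OCc3ccccc3)c2CO)CO)cc1 | intermediate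
12 | 2,4-bis(benzyloxy)-3,5-dimethoxy-6-[1-(4-methoxyphenyl)-2-oxoethoxy]benzaldehyde (racemic, one enantiomer drawn) | COc1ccc([C@@H](Oc2c(OC)c(OCc3ccccc3)c(OC)c(OCc3ccccc3)c2C=O)C=O)cc1 | intermediate
13 | rac-(2R*,3R*)-5,7-bis(benzyloxy)-3-hydroxy-6,8-dimethoxy-2-(4-methoxyphenyl)chroman-4-one (trans, one enantiomer drawn) | COc1ccc([C@@H]2[C@H](C(=O)c3c(OCc4ccccc4)c(OC)c(OCc4ccccc4)c(OC)c3O2)O)cc1 | intermediate
14 | 5,7-bis(benzyloxy)-6,8-dimethoxy-2-(4-methoxyphenyl)chromane-3,4-dione (racemic, one enantiomer drawn, not isolated) | COc1ccc([C@@H]2C(=O)C(=O)c3c(OCc4ccccc4)c(OC)c(OCc4ccccc4)c(OC)c3O2)cc1 | intermediate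
15 | 5,7-bis(benzyloxy)-3-hydroxy-6,8-dimethoxy-2-(4-methoxyphenyl)-4H-chromen-4-one | COc1ccc(-c2oc3c(OC)c(OCc4ccccc4)c(OC)c(OCc4ccccc4)c3c(=O)c2O)cc1 | intermediate
16 | 5,7-bis(benzyloxy)-3,6,8-trimethoxy-2-(4-methoxyphenyl)-4H-chromen-4-one | COc1ccc(-c2oc3c(OC)c(OCc4ccccc4)c(OC)c(OCc4ccccc4)c3c(=O)c2OC)cc1 | intermediate
17 | 5,7-dihydroxy-3,6,8-trimethoxy-2-(4-methoxyphenyl)-4H-chromen-4-one | COc1ccc(-c2oc3c(OC)c(O)c(OC)c(O)c3c(=O)c2OC)cc1 | target

Total step count: 13. Longest linear sequence: 12 (steps 1–5 and 7–13; step 6 is a one-step side branch).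

Steps most likely to fail

Step 10. Three processes could defeat the cyclisation.
- The carbene may activate the aliphatic formyl group. Aryloxide loss from that hydroxy-enamine then drains the material by internal redox.
- The amine base may trigger the 5-exo aldol of the C2 enolate.
- Carbene addition to the doubly ortho-substituted aromatic aldehyde may be too slow.

The fallback keeps the C3–C4 bond but forms it reductively. It sets out from 12. Treatment with SmI2 and t-BuOH in THF at −78 °C to rt is the known intramolecular pinacol coupling of 1,6-dialdehydes. The aromatic formyl group should be reduced first, and its ketyl adds to the aliphatic aldehyde. This should give 2,3-trans-3,4-cis-5,7-bis(benzyloxy)-6,8-dimethoxy-2-(4-methoxyphenyl)chromane-3,4-diol F1, and any diastereomer serves. IBX in DMSO oxidises 1,2-diols to 1,2-diones without C–C cleavage, so it should take the diol through dione 14, which tautomerises. The sequence rejoins the route at 15.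

Step 9. Three processes could defeat the double oxidation.
- The half-oxidised hydroxy aldehyde may close to a seven-membered lactol and be over-oxidised.
- The very electron-rich benzylic alcohol may ionise.
- The enolisable aldehyde may decompose during isolation.

The fallback reaches the aliphatic aldehyde by partial reduction instead of alcohol oxidation. It sets out from 10. Trimethyl orthoformate with catalytic PPTS in MeOH should give methyl 2-[3,5-bis(benzyloxy)-2-(dimethoxymethyl)-4,6-dimethoxyphenoxy]-2-(4-methoxyphenyl)acetate F2. DIBAL-H (1.1 equiv) in toluene at −78 °C benefits from a tetrahedral intermediate chelated by the α-aryloxy oxygen. It should stop at 2-[3,5-bis(benzyloxy)-2-(dimethoxymethyl)-4,6-dimethoxyphenoxy]-2-(4-methoxyphenyl)acetaldehyde F3. PPTS in wet acetone cleaves the labile electron-rich acetal, and the sequence rejoins the route at 12.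

Step 3. Three processes could defeat the double hydroxylation.
- The second C–Br exchange may stall.
- Hydrodebromination may compete.
- The electron-rich resorcinol may be oxidised by air in hot base.

The fallback makes the C–O bonds through C–B bonds. It sets out from 3. Miyaura borylation (B2pin2, PdCl2(dppf), KOAc, dioxane, 90 °C) should give 2,2'-[5-(benzyloxy)-4,6-dimethoxy-1,3-phenylene]bis(4,4,5,5-tetramethyl-1,3,2-dioxaborolane) F4. Oxidation with H2O2 and NaOH in THF at 0 °C converts both boronates into phenols under cold, brief conditions. The sequence rejoins the route at 4.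

Further compounds
F1 | step 10 | 2,3-trans-3,4-cis-5,7-bis(benzyloxy)-6,8-dimethoxy-2-(4-methoxyphenyl)chromane-3,4-diol (racemic, one enantiomer drawn) | COc1ccc([C@@H]2[C@H]([C@@H](O)c3c(OCc4ccccc4)c(OC)c(OCc4ccccc4)c(OC)c3O2)O)cc1
F2 | step 9 | methyl 2-[3,5-bis(benzyloxy)-2-(dimethoxymethyl)-4,6-dimethoxyphenoxy]-2-(4-methoxyphenyl)acetate (racemic, one enantiomer drawn) | COc1ccc([C@@H](Oc2c(OC)c(OCc3ccccc3)c(OC)c(OCc3ccccc3)c2C(OC)OC)C(=O)OC)cc1
F3 | step 9 | 2-[3,5-bis(benzyloxy)-2-(dimethoxymethyl)-4,6-dimethoxyphenoxy]-2-(4-methoxyphenyl)acetaldehyde (racemic, one enantiomer drawn) | COc1ccc([C@@H](Oc2c(OC)c(OCc3ccccc3)c(OC)c(OCc3ccccc3)c2C(OC)OC)C=O)cc1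
F4 | step 3 | 2,2'-[5-(benzyloxy)-4,6-dimethoxy-1,3-phenylene]bis(4,4,5,5-tetramethyl-1,3,2-dioxaborolane) | COc1c(B2OC(C)(C)C(C)(C)O2)cc(B2OC(C)(C)C(C)(C)O2)c(OC)c1OCc1ccccc1
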